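**Retrosynthetic overview**

1. Target ⇒ endo [4+2] cycloaddition, the last step, which builds the norbornene, both bridgeheads and the spiro centre: 5‑acetoxycyclopentadiene 32 (made in the flask from tertiary carbinol 15) plus seco‑eudesmanolide dienophile 31.
2. 15 ⇒ 13 (ketone reduction, acetylation). 13 ⇒ 11 by the key step: SmI2 closes the seven‑membered ring through C6–C7, then the 12,8‑lactone closes. Enabling feature: C6 is the CH2 on C5 of the five‑membered ring, i.e. the vinylogous α‑position of the C2=O/C1=C5 enone, and C7 is the β‑carbon of the future α‑methylene‑γ‑lactone, i.e. the SN2′ terminus of a 2‑(acetoxymethyl)enoate.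
3. 11 ⇒ cross‑metathesis, aldehyde vinylation and Stork–Danheiser transposition on the pyran‑fused vinylogous ester 6 ⇐ organocatalytic Michael addition of cyclopentane‑1,3‑dione to crotonaldehyde (sets C10); the C2–O–C8 acetal ring is temporary.
4. 31 ⇒ organocerium methyl addition to enone 30 ⇐ aldol condensation ⇐ indium Barbier lactone 27 ⇐ (R)‑citronellol (chiral pool, side‑chain centre) plus bromide 19.
5. Ring order: cyclopentenone (from 1) → temporary dihydropyran → cycloheptene → γ‑lactone (upper half); γ‑lactone → cyclohexenone (lower half); norbornene last.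

Key step: step 7

Remark: guaiane numbering (C1–C15, α = face of H‑7) is used for the upper half and primed locants for the lower half; the acetal carbon of 3–7 and the carbinol carbon C4 of 5–15 are carried as epimer mixtures that vanish later, so their SMILES carry no descriptor.

Step 1
Reactants: 1 cyclopentane‑1,3‑dione; 2 (E)‑but‑2‑enal
Product: 4 (4R)‑2‑methoxy‑4‑methyl‑3,4,6,7‑tetrahydrocyclopenta[b]pyran‑5(2H)‑one, via lactol 3 (not isolated)
Conditions: (S)‑α,α‑diphenylprolinol TMS ether (10 mol%; enantiomer chosen for 4R), PhCO2H (10 mol%), CH2Cl2, 0 °C → rt; then MeOH, PPTS (cat.)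
Reagents that add atoms: methanol, CO
Why: Iminium‑activated organocatalytic Michael addition of the dione to the enal (the catalyst shields one face of the E‑iminium ion and should set C10 as R), followed by lactol closure on the enol oxygen and acetalisation, gives a cyclic vinylogous ester that masks the aldehyde.

Step 2
Reactants: 4 (4R)‑2‑methoxy‑4‑methyl‑3,4,6,7‑tetrahydrocyclopenta[b]pyran‑5(2H)‑one
Product: 5 (4R)‑2‑methoxy‑4,6‑dimethyl‑3,4,6,7‑tetrahydrocyclopenta[b]pyran‑5(2H)‑one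
Conditions: LDA, THF, −78 °C; MeI
Reagents that add atoms: iodomethane, CI
Why: Stork–Danheiser α′‑alkylation: the kinetic enolate of the 3‑alkoxy‑enone forms at the CH2 next to the carbonyl and is methylated there (the new centre is inconsequential).

Step 3
Reactants: 5 (4R)‑2‑methoxy‑4,6‑dimethyl‑3,4,6,7‑tetrahydrocyclopenta[b]pyran‑5(2H)‑one
Product: 6 (4R)‑6‑hydroxy‑2‑methoxy‑4,6‑dimethyl‑3,4,6,7‑tetrahydrocyclopenta[b]pyran‑5(2H)‑one
Conditions: LDA, THF, −78 °C; 2‑(phenylsulfonyl)‑3‑phenyloxaziridine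
Reagents that add atoms: 2‑(phenylsulfonyl)‑3‑phenyloxaziridine, O=S(=O)(c1ccccc1)N1OC1c1ccccc1
Why: A second α′‑deprotonation gives the fully substituted enolate, which is hydroxylated by oxygen transfer from the N‑sulfonyloxaziridine (Davis oxidation); this carbinol becomes the leaving group of step 20, so its configuration does not matter.

Step 4
Reactants: 6 (4R)‑6‑hydroxy‑2‑methoxy‑4,6‑dimethyl‑3,4,6,7‑tetrahydrocyclopenta[b]pyran‑5(2H)‑one
Product: 8 (3R)‑3‑[2‑(chloromethyl)‑3‑hydroxy‑3‑methyl‑5‑oxocyclopent‑1‑en‑1‑yl]butanal, via chlorohydrin 7 (not isolated)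
Conditions: ICH2Cl, MeLi·LiBr (3 equiv), THF, −78 °C; then 1 M HCl, THF, 0 °C
Reagents that add atoms: chloroiodomethane, ClCI; water, O
Why: Stork–Danheiser 1,2‑addition/transposition: chloromethyllithium from I/Li exchange adds to the vinylogous ester carbonyl, and acid ionises the tertiary carbinol through the enol ether so that hydrolysis releases the transposed C2 enone, the chloromethyl group on C5 and the C8 aldehyde in one work‑up.

Step 5
Reactants: 8 (3R)‑3‑[2‑(chloromethyl)‑3‑hydroxy‑3‑methyl‑5‑oxocyclopent‑1‑en‑1‑yl]butanal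
Product: 9 3‑(chloromethyl)‑4‑hydroxy‑2‑[(2R,4R)‑4‑hydroxyhex‑5‑en‑2‑yl]‑4‑methylcyclopent‑2‑en‑1‑one
Conditions: (CH2=CH)2Zn (2.5 equiv), (−)‑MIB (10 mol%; enantiomer chosen for the R carbinol), toluene, −10 °C
Reagents that add atoms: divinylzinc, C=C[Zn]C=C
Why: Amino‑alcohol‑catalysed asymmetric addition of a vinylzinc reagent is aldehyde‑selective (ketone and allylic chloride are left) and the ligand should fix the C8 carbinol as R by reagent control.

Step 6
Reactants: 9 3‑(chloromethyl)‑4‑hydroxy‑2‑[(2R,4R)‑4‑hydroxyhex‑5‑en‑2‑yl]‑4‑methylcyclopent‑2‑en‑1‑one; 10 methyl 2‑(acetoxymethyl)acrylate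
Product: 11 methyl (2E,4R,6R)‑2‑(acetoxymethyl)‑6‑[2‑(chloromethyl)‑3‑hydroxy‑3‑methyl‑5‑oxocyclopent‑1‑en‑1‑yl]‑4‑hydroxyhept‑2‑enoate
Conditions: Hoveyda–Grubbs II (10 mol%), 10 (5 equiv), CH2Cl2, 40 °C
Reagents that add atoms: none
Why: Olefin cross‑metathesis of the allylic alcohol with an excess of the 1,1‑disubstituted acrylate should give the trisubstituted enoate with the ester trans to the carbinol carbon, as known for methacrylate partners.

Step 7
Reactants: 11 methyl (2E,4R,6R)‑2‑(acetoxymethyl)‑6‑[2‑(chloromethyl)‑3‑hydroxy‑3‑methyl‑5‑oxocyclopent‑1‑en‑1‑yl]‑4‑hydroxyhept‑2‑enoate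
Product: 13 4‑hydroxy‑2‑oxoguaia‑1(5),11(13)‑dien‑12,8α‑olide (7αH,8βH,10β‑methyl), via hydroxy ester 12 (not isolated)
Conditions: SmI2 (2.5 equiv), THF, −78 → 0 °C; then p‑TsOH (cat.), CH2Cl2, rt
Reagents that add atoms: none
Why: Proposed new method: SmI2 should transfer two electrons to the 3‑(chloromethyl)enone, chloride leaving from the vinylogous α‑position to give a samarium(III) dienolate whose exocyclic γ‑carbon C6 adds 7‑exo‑trig to the enoate β‑carbon C7; the ester enolate then expels acetate (net intramolecular SN2′, creating the exocyclic methylene) and the C8 hydroxyl lactonises onto the new acrylate (5‑exo‑trig acyl substitution). The closest known chemistry is the SmI2 cleavage of γ‑heterosubstituted enones to dienolates, Reformatsky‑type additions of samarium enolates, and SN2′ substitution of Morita–Baylis–Hillman acetates by soft carbanions. The new centre C7 should be controlled by allylic 1,3‑strain: H‑8 eclipses the enoate plane and the tether holds C6 on the face of C9, so the C6–C7 bond forms anti to O‑8 and retentive lactonisation gives the trans‑fused lactone. The step needs reduction of the C–Cl bond before the acetoxy‑enoate, which the lower‑lying enone acceptor should secure. It also needs γ‑ rather than α‑attack of the dienolate, which is favoured because α‑attack would build a spiro cyclopentane with a quaternary carbon and lose conjugation.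

Step 8
Reactants: 13 4‑hydroxy‑2‑oxoguaia‑1(5),11(13)‑dien‑12,8α‑olide
Product: 14 2α,4‑dihydroxyguaia‑1(5),11(13)‑dien‑12,8α‑olide (2R)
Conditions: (S)‑Me‑CBS (0.2 equiv), catecholborane (2.2 equiv), toluene, −78 °C
Reagents that add atoms: none
Why: Corey–Bakshi–Shibata reduction: the oxazaborolidine distinguishes the fully substituted alkenyl flank from the CH2 flank and should deliver hydride to give the 2R allylic alcohol by reagent control, the α‑methylene lactone being inert to catecholborane at this temperature.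

Step 9
Reactants: 14 2α,4‑dihydroxyguaia‑1(5),11(13)‑dien‑12,8α‑olide
Product: 15 2α‑acetoxy‑4‑hydroxyguaia‑1(5),11(13)‑dien‑12,8α‑olide
Conditions: Ac2O, pyridine, DMAP (cat.), CH2Cl2, 0 °C
Reagents that add atoms: acetic anhydride, CC(=O)OC(C)=O
Why: DMAP‑catalysed acylation should take only the secondary allylic hydroxyl, the tertiary carbinol being too hindered at 0 °C.

Step 10
Reactants: 16 methyl acrylate; 17 2,2‑dimethoxyacetaldehyde
Product: 18 methyl 3‑hydroxy‑4,4‑dimethoxy‑2‑methylidenebutanoate (racemic)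
Conditions: DABCO (0.5 equiv), dioxane/H2O, rt
Reagents that add atoms: none
Why: Morita–Baylis–Hillman reaction of an unhindered acrylate with a reactive α,α‑dialkoxy aldehyde.

Step 11
Reactants: 18 methyl 3‑hydroxy‑4,4‑dimethoxy‑2‑methylidenebutanoate
Product: 19 methyl (2Z)‑2‑(bromomethyl)‑4,4‑dimethoxybut‑2‑enoate
Conditions: NBS, Me2S, CH2Cl2, −20 → 0 °C
Reagents that add atoms: N‑bromosuccinimide, O=C1CCC(=O)N1Br
Why: Bromosulfonium activation of the allylic alcohol and SN2′ attack of bromide (Corey–Kim‑type conditions) should give the (Z)‑2‑(bromomethyl)enoate without touching the acetal.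

Step 12
Reactants: 20 (R)‑citronellol; 21 allyl acetate
Product: 22 (4S,6R)‑6,10‑dimethylundeca‑1,9‑dien‑4‑ol
Conditions: [Ir(cod)Cl]2 (2.5 mol%), Cl,MeO‑BIPHEP (5 mol%; enantiomer chosen for 4S), 3‑nitrobenzoic acid (10 mol%), Cs2CO3 (20 mol%), THF, 100 °C
Reagents that add atoms: none
Why: Iridium‑catalysed transfer‑hydrogenative carbonyl allylation from the alcohol oxidation level: the alcohol is dehydrogenated in the flask, the allyliridium complex adds to the transient aldehyde, and the chiral bisphosphine should set the carbinol independently of the remote methyl centre.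

Step 13
Reactants: 22 (4S,6R)‑6,10‑dimethylundeca‑1,9‑dien‑4‑ol
Product: 23 (4R,6S)‑4‑methylnon‑8‑ene‑1,6‑diol
Conditions: O3 (1.0 equiv, Sudan III end point), CH2Cl2/MeOH, −78 °C; NaBH4, −78 → 0 °C
Reagents that add atoms: ozone, [O-][O+]=O
Why: Ozone attacks the electron‑rich trisubstituted alkene much faster than the terminal vinyl group (indicator‑controlled ozonolysis), and borohydride work‑up reduces the ozonide to the primary alcohol.

Step 14
Reactants: 23 (4R,6S)‑4‑methylnon‑8‑ene‑1,6‑diol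
Product: 24 (4R,6S)‑6‑hydroxy‑4‑methylnon‑8‑en‑1‑yl acetate
Conditions: AcCl, 2,4,6‑collidine, CH2Cl2, −78 °C
Reagents that add atoms: acetyl chloride, CC(=O)Cl
Why: Low‑temperature acylation with acetyl chloride and a hindered pyridine discriminates the primary from the secondary hydroxyl.

Step 15
Reactants: 24 (4R,6S)‑6‑hydroxy‑4‑methylnon‑8‑en‑1‑yl acetate
Product: 25 (4R,6R)‑6‑hydroxy‑4‑methyl‑8‑oxooctyl acetate
Conditions: O3, CH2Cl2, −78 °C; PPh3
Reagents that add atoms: ozone, [O-][O+]=O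
Why: Ozonolysis of the remaining terminal alkene with phosphine work‑up gives the β‑hydroxy aldehyde, which is used crude to avoid β‑elimination.

Step 16
Reactants: 25 (4R,6R)‑6‑hydroxy‑4‑methyl‑8‑oxooctyl acetate; 19 methyl (2Z)‑2‑(bromomethyl)‑4,4‑dimethoxybut‑2‑enoate
Product: 27 (4R,6R)‑7‑[(2S,3S)‑3‑(dimethoxymethyl)‑4‑methylidene‑5‑oxooxolan‑2‑yl]‑6‑hydroxy‑4‑methylheptyl acetate, via hydroxy ester 26 (not isolated)
Conditions: In powder, THF/H2O 1:1, rt; then PPTS (cat.), CH2Cl2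
Reagents that add atoms: none
Why: Indium‑mediated Barbier allylation in water: the allylindium attacks through its γ‑carbon in a chair transition state (syn adduct, hence cis lactone) while In(III) chelation between the aldehyde and the free β‑hydroxyl should direct attack anti to the chain (1,3‑anti), so the sacrificial carbinol relays absolute configuration to C8′ and C7′ before acid closes the γ‑lactone.

Step 17
Reactants: 27 (4R,6R)‑7‑[(2S,3S)‑3‑(dimethoxymethyl)‑4‑methylidene‑5‑oxooxolan‑2‑yl]‑6‑hydroxy‑4‑methylheptyl acetate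
Product: 28 (4R)‑7‑[(2S,3S)‑3‑(dimethoxymethyl)‑4‑methylidene‑5‑oxooxolan‑2‑yl]‑4‑methyl‑6‑oxoheptyl acetate
Conditions: Dess–Martin periodinane, NaHCO3, CH2Cl2, 0 °C → rt
Reagents that add atoms: none
Why: Buffered Dess–Martin oxidation removes the relay carbinol without β‑elimination of the lactone oxygen.

Step 18
Reactants: 28 (4R)‑7‑[(2S,3S)‑3‑(dimethoxymethyl)‑4‑methylidene‑5‑oxooxolan‑2‑yl]‑4‑methyl‑6‑oxoheptyl acetate
Product: 30 (4R)‑4‑[(3aS,7aS)‑3‑methylidene‑2,6‑dioxo‑2,3,3a,6,7,7a‑hexahydro‑1‑benzofuran‑5‑yl]pentyl acetate, via keto aldehyde 29 (not isolated)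
Conditions: TFA/H2O/CH2Cl2, 0 °C; then Bn2NH·TFA (cat.), benzene, 50 °C
Reagents that add atoms: none
Why: Acetal hydrolysis followed by aminium‑catalysed intramolecular aldol condensation (6‑enolexo; only the CH2 on the side‑chain flank of the ketone can reach the aldehyde) should give the 2‑substituted cyclohexenone with the ring fusion untouched.

Step 19
Reactants: 30 (4R)‑4‑[(3aS,7aS)‑3‑methylidene‑2,6‑dioxo‑2,3,3a,6,7,7a‑hexahydro‑1‑benzofuran‑5‑yl]pentyl acetate
Product: 31 (4R)‑4‑[(3aS,6R,7aS)‑6‑hydroxy‑6‑methyl‑3‑methylidene‑2‑oxo‑2,3,3a,6,7,7a‑hexahydro‑1‑benzofuran‑5‑yl]pentyl acetate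
Conditions: MeMgBr (1.5 equiv), CeCl3 (1.6 equiv), THF, −78 °C
Reagents that add atoms: methylmagnesium bromide, C[Mg]Br
Why: Organocerium 1,2‑addition is carbonyl‑selective over lactone and acetate at −78 °C and should occur from the convex face of the cis‑fused bicycle, anti to the lactone ring, placing the new hydroxyl cis to the lactone oxygen.

Step 20
Reactants: 15 2α‑acetoxy‑4‑hydroxyguaia‑1(5),11(13)‑dien‑12,8α‑olide; 31 (4R)‑4‑[(3aS,6R,7aS)‑6‑hydroxy‑6‑methyl‑3‑methylidene‑2‑oxo‑2,3,3a,6,7,7a‑hexahydro‑1‑benzofuran‑5‑yl]pentyl acetate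
Product: 33 CNP0257312.1 (target), via acetoxydiene 32 (not isolated)
Conditions: Martin sulfurane (1.0 equiv), CH2Cl2, −20 °C; after its consumption 31 (3 equiv), toluene (2 M), 25–40 °C (or 10 kbar)
Reagents that add atoms: none
Why: Dehydration of the tertiary allylic carbinol toward the ring CH2 unveils the 5‑acetoxycyclopentadiene at low temperature, and the biomimetic Diels–Alder reaction with the α‑methylene lactone should proceed endo (lactone carbonyl under the diene), on the diene face syn to the acetoxy group and anti to the C10 methyl, on the convex face of 31, with the CH2 terminus bonding to the substituted diene terminus C1.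

**Compound list**

1 | cyclopentane‑1,3‑dione | O=C1CCC(=O)C1 | starting material
2 | (E)‑but‑2‑enal | C/C=C/C=O | starting material
3 | (4R)‑2‑hydroxy‑4‑methyl‑3,4,6,7‑tetrahydrocyclopenta[b]pyran‑5(2H)‑one | OC1C[C@@H](C)C2=C(O1)CCC2=O | intermediate
4 | (4R)‑2‑methoxy‑4‑methyl‑3,4,6,7‑tetrahydrocyclopenta[b]pyran‑5(2H)‑one | COC1C[C@@H](C)C2=C(O1)CCC2=O | intermediate
5 | (4R)‑2‑methoxy‑4,6‑dimethyl‑3,4,6,7‑tetrahydrocyclopenta[b]pyran‑5(2H)‑one | COC1C[C@@H](C)C2=C(O1)CC(C)C2=O | intermediate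
6 | (4R)‑6‑hydroxy‑2‑methoxy‑4,6‑dimethyl‑3,4,6,7‑tetrahydrocyclopenta[b]pyran‑5(2H)‑one | COC1C[C@@H](C)C2=C(O1)CC(C)(O)C2=O | intermediate
7 | (4R)‑5‑(chloromethyl)‑2‑methoxy‑4,6‑dimethyl‑2,3,4,5,6,7‑hexahydrocyclopenta[b]pyran‑5,6‑diol | COC1C[C@@H](C)C2=C(O1)CC(C)(O)C2(O)CCl | intermediate
8 | (3R)‑3‑[2‑(chloromethyl)‑3‑hydroxy‑3‑methyl‑5‑oxocyclopent‑1‑en‑1‑yl]butanal | O=CC[C@@H](C)C1=C(CCl)C(C)(O)CC1=O | intermediate
9 | 3‑(chloromethyl)‑4‑hydroxy‑2‑[(2R,4R)‑4‑hydroxyhex‑5‑en‑2‑yl]‑4‑methylcyclopent‑2‑en‑1‑one | C=C[C@H](O)C[C@@H](C)C1=C(CCl)C(C)(O)CC1=O | intermediate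
10 | methyl 2‑(acetoxymethyl)acrylate | C=C(COC(C)=O)C(=O)OC | starting material
11 | methyl (2E,4R,6R)‑2‑(acetoxymethyl)‑6‑[2‑(chloromethyl)‑3‑hydroxy‑3‑methyl‑5‑oxocyclopent‑1‑en‑1‑yl]‑4‑hydroxyhept‑2‑enoate | CC(=O)OC/C(C(=O)OC)=C\[C@H](O)C[C@@H](C)C1=C(CCl)C(C)(O)CC1=O | intermediate
12 | methyl 2‑[(5S,6R,8R)‑3,6‑dihydroxy‑3,8‑dimethyl‑1‑oxo‑1,2,3,4,5,6,7,8‑octahydroazulen‑5‑yl]prop‑2‑enoate | C=C(C(=O)OC)[C@@H]1CC2=C(C(=O)CC2(C)O)[C@H](C)C[C@H]1O | intermediate
13 | 4‑hydroxy‑2‑oxoguaia‑1(5),11(13)‑dien‑12,8α‑olide (7S,8R,10R) | C=C1C(=O)O[C@@H]2C[C@@H](C)C3=C(C[C@@H]12)C(C)(O)CC3=O | intermediate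
14 | 2α,4‑dihydroxyguaia‑1(5),11(13)‑dien‑12,8α‑olide (2R,7S,8R,10R) | C=C1C(=O)O[C@@H]2C[C@@H](C)C3=C(C[C@@H]12)C(C)(O)C[C@H]3O | intermediate
15 | 2α‑acetoxy‑4‑hydroxyguaia‑1(5),11(13)‑dien‑12,8α‑olide | C=C1C(=O)O[C@@H]2C[C@@H](C)C3=C(C[C@@H]12)C(C)(O)C[C@H]3OC(C)=O | intermediate
16 | methyl acrylate | C=CC(=O)OC | starting material
17 | 2,2‑dimethoxyacetaldehyde | COC(OC)C=O | starting material
18 | methyl 3‑hydroxy‑4,4‑dimethoxy‑2‑methylidenebutanoate | C=C(C(O)C(OC)OC)C(=O)OC | intermediate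
19 | methyl (2Z)‑2‑(bromomethyl)‑4,4‑dimethoxybut‑2‑enoate | BrC/C(C(=O)OC)=C\C(OC)OC | intermediate
20 | (R)‑citronellol, (3R)‑3,7‑dimethyloct‑6‑en‑1‑ol | OCC[C@H](C)CCC=C(C)C | starting material
21 | allyl acetate | C=CCOC(C)=O | starting material
22 | (4S,6R)‑6,10‑dimethylundeca‑1,9‑dien‑4‑ol | C=CC[C@H](O)C[C@H](C)CCC=C(C)C | intermediate
23 | (4R,6S)‑4‑methylnon‑8‑ene‑1,6‑diol | C=CC[C@H](O)C[C@H](C)CCCO | intermediate
24 | (4R,6S)‑6‑hydroxy‑4‑methylnon‑8‑en‑1‑yl acetate | C=CC[C@H](O)C[C@H](C)CCCOC(C)=O | intermediate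
25 | (4R,6R)‑6‑hydroxy‑4‑methyl‑8‑oxooctyl acetate | O=CC[C@H](O)C[C@H](C)CCCOC(C)=O | intermediate
26 | methyl (3S,4S,6R,8R)‑11‑acetoxy‑3‑(dimethoxymethyl)‑4,6‑dihydroxy‑8‑methyl‑2‑methylideneundecanoate | C=C(C(=O)OC)[C@H](C(OC)OC)[C@@H](O)C[C@H](O)C[C@H](C)CCCOC(C)=O | intermediate
27 | (4R,6R)‑7‑[(2S,3S)‑3‑(dimethoxymethyl)‑4‑methylidene‑5‑oxooxolan‑2‑yl]‑6‑hydroxy‑4‑methylheptyl acetate | C=C1C(=O)O[C@@H](C[C@H](O)C[C@H](C)CCCOC(C)=O)[C@H]1C(OC)OC | intermediate
28 | (4R)‑7‑[(2S,3S)‑3‑(dimethoxymethyl)‑4‑methylidene‑5‑oxooxolan‑2‑yl]‑4‑methyl‑6‑oxoheptyl acetate | C=C1C(=O)O[C@@H](CC(=O)C[C@H](C)CCCOC(C)=O)[C@H]1C(OC)OC | intermediate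
29 | (4R)‑7‑[(2S,3S)‑3‑formyl‑4‑methylidene‑5‑oxooxolan‑2‑yl]‑4‑methyl‑6‑oxoheptyl acetate | C=C1C(=O)O[C@@H](CC(=O)C[C@H](C)CCCOC(C)=O)[C@H]1C=O | intermediate
30 | (4R)‑4‑[(3aS,7aS)‑3‑methylidene‑2,6‑dioxo‑2,3,3a,6,7,7a‑hexahydro‑1‑benzofuran‑5‑yl]pentyl acetate | C=C1C(=O)O[C@H]2CC(=O)C([C@H](C)CCCOC(C)=O)=C[C@H]21 | intermediate
31 | (4R)‑4‑[(3aS,6R,7aS)‑6‑hydroxy‑6‑methyl‑3‑methylidene‑2‑oxo‑2,3,3a,6,7,7a‑hexahydro‑1‑benzofuran‑5‑yl]pentyl acetate | C=C1C(=O)O[C@H]2C[C@@](C)(O)C([C@H](C)CCCOC(C)=O)=C[C@H]21 | intermediate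
32 | 2α‑acetoxyguaia‑1(5),3,11(13)‑trien‑12,8α‑olide (2R,7S,8R,10R) | C=C1C(=O)O[C@@H]2C[C@@H](C)C3=C(C[C@@H]12)C(C)=C[C@H]3OC(C)=O | intermediate
33 | CNP0257312.1 | C=C1C(=O)O[C@@H]2C[C@@H](C)[C@]34C[C@]5(C(=O)O[C@H]6C[C@@](C)(O)C([C@H](C)CCCOC(C)=O)=C[C@H]65)[C@H](C(C)=C3C[C@@H]12)[C@H]4OC(C)=O | target

**Step count and risks**

Total step count: 20. Longest linear sequence: 10 steps (steps 1–9, then 20).

Steps most likely to fail:

1. Step 7 (Proposed new method). The samarium dienolate may be protonated by the two free hydroxyls, or react through its α‑carbon, faster than it closes the seven‑membered ring. The fallback sets out from 11. The allylic chloride is displaced with sodium benzenesulfinate in DMF to give sulfone F1. DBU in MeCN then generates the sulfonyl‑stabilised carbanion, which closes the ring by intramolecular Michael addition/β‑acetoxy elimination (the established SN2′ behaviour of soft carbanions toward Morita–Baylis–Hillman acetates) to hydroxy ester F2, and PPTS lactonises this to lactone sulfone F3. Reductive desulfonylation of the vinylogous β‑keto sulfone (aluminium amalgam or SmI2/HMPA) returns to the route at 13.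

2. Step 20. The 5‑acetoxydiene may undergo [1,5]‑hydrogen shift to enol acetates, the dehydration may run toward the exocyclic methyl, or 32 may dimerise with itself faster than it is intercepted. The fallback sets out from 13 and 31 and moves the cycloaddition to the ketone oxidation level. 31 is silylated (TMSCl, imidazole) to silyl ether F4. 13 is dehydrated with Burgess reagent in the presence of F4, and the transient cyclopentadienone F5 is trapped by Diels–Alder reaction as norbornen‑7‑one F6. NaBH4 should attack the bridging ketone from the alkene side to give alcohol F7 (hydroxyl anti to the alkene). Acetylation gives acetate F8 and HF·pyridine removes the silyl group, returning to the route at 33.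

3. Step 18. Under the aminium catalyst the exocyclic methylene may migrate into conjugation or add the amine, and the formyl‑bearing centre may epimerise by enolisation. The fallback sets out from 28 and masks the methylene lactone. Dimethylamine is added to give amine adduct F9. Acetal hydrolysis to keto aldehyde F10 and aldol condensation give amino enone F11. Quaternisation with MeI to ammonium salt F12 and elimination with NaHCO3 regenerate the α‑methylene lactone, returning to the route at 30.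

**Further compounds**

F1 | step 7 | methyl (2E,4R,6R)‑2‑(acetoxymethyl)‑4‑hydroxy‑6‑{3‑hydroxy‑3‑methyl‑5‑oxo‑2‑[(phenylsulfonyl)methyl]cyclopent‑1‑en‑1‑yl}hept‑2‑enoate | CC(=O)OC/C(C(=O)OC)=C\[C@H](O)C[C@@H](C)C1=C(CS(=O)(=O)c2ccccc2)C(C)(O)CC1=O
F2 | step 7 | 6‑(phenylsulfonyl) analogue of hydroxy ester 12 | C=C(C(=O)OC)[C@@H]1C(S(=O)(=O)c3ccccc3)C2=C(C(=O)CC2(C)O)[C@H](C)C[C@H]1O
F3 | step 7 | 6‑(phenylsulfonyl) analogue of lactone 13 | C=C1C(=O)O[C@@H]2C[C@@H](C)C3=C(C(S(=O)(=O)c4ccccc4)[C@@H]12)C(C)(O)CC3=O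
F4 | step 20 | trimethylsilyl ether of 31 | C=C1C(=O)O[C@H]2C[C@@](C)(O[Si](C)(C)C)C([C@H](C)CCCOC(C)=O)=C[C@H]21
F5 | step 20 | 2‑oxoguaia‑1(5),3,11(13)‑trien‑12,8α‑olide (cyclopentadienone) | C=C1C(=O)O[C@@H]2C[C@@H](C)C3=C(C[C@@H]12)C(C)=CC3=O
F6 | step 20 | bridging‑ketone analogue of 33 as the trimethylsilyl ether | C=C1C(=O)O[C@@H]2C[C@@H](C)[C@]34C[C@]5(C(=O)O[C@H]6C[C@@](C)(O[Si](C)(C)C)C([C@H](C)CCCOC(C)=O)=C[C@H]65)[C@H](C(C)=C3C[C@@H]12)C4=O
F7 | step 20 | bridge alcohol (deacetyl analogue of 33) as the trimethylsilyl ether | C=C1C(=O)O[C@@H]2C[C@@H](C)[C@]34C[C@]5(C(=O)O[C@H]6C[C@@](C)(O[Si](C)(C)C)C([C@H](C)CCCOC(C)=O)=C[C@H]65)[C@H](C(C)=C3C[C@@H]12)[C@H]4O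
F8 | step 20 | trimethylsilyl ether of 33 | C=C1C(=O)O[C@@H]2C[C@@H](C)[C@]34C[C@]5(C(=O)O[C@H]6C[C@@](C)(O[Si](C)(C)C)C([C@H](C)CCCOC(C)=O)=C[C@H]65)[C@H](C(C)=C3C[C@@H]12)[C@H]4OC(C)=O
F9 | step 18 | dimethylamine adduct of 28 | CN(C)CC1C(=O)O[C@@H](CC(=O)C[C@H](C)CCCOC(C)=O)[C@H]1C(OC)OC
F10 | step 18 | dimethylamine adduct of keto aldehyde 29 | CN(C)CC1C(=O)O[C@@H](CC(=O)C[C@H](C)CCCOC(C)=O)[C@H]1C=O
F11 | step 18 | dimethylamine adduct of 30 | CN(C)CC1C(=O)O[C@H]2CC(=O)C([C@H](C)CCCOC(C)=O)=C[C@H]21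
F12 | step 18 | trimethylammonium iodide of F11 | C[N+](C)(C)CC1C(=O)O[C@H]2CC(=O)C([C@H](C)CCCOC(C)=O)=C[C@H]21.[I-]
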